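The constants used here are those of an exercise; the result is computed.

substrate 0.050 M; salt in the second phase 0.0600 M; capture agent 1.00 mM; spent carrier 1.0 mM; time 2.5 min; volume of the second phase over the first 0.50

- product and crystals together at 2.5 min, in percent of the substrate charged
- the change that raises the amount of product and crystals together at 2.5 min, in percent of the substrate charged most ("none" if none brings more than 2 percentage points) (Sunday's / Wednesday's / Tuesday's / none)
- amount of product and crystals together at 2.5 min, in percent of the substrate charged, after Sunday's

- product is meant together with its crystals
- in the second phase: salt in the second phase, spent salt in the second phase; everything else is in the first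
- charges count per volume of the first phase; a concentration in a rate is the amount of a species over the volume of its own phase; every rate counts per litre of the first phase
- solid, in amounts per volume of the solution: crystals
- run time (flask): 2.5 min

    spent carrier + salt in the second phase ⇌ fresh carrier + spent salt in the second phase (K1 = 1.6, k1 = 290 /M/s)
    substrate + fresh carrier → product + spent carrier (k2 = 14 /M/s)
    spent carrier + capture agent → trapped intermediate (k3 = 1.3 /M/s)
    crystals ⇌ product, rate k4*(cs4 - [product]) while solid is left; crystals form when [product] > cs4 (cs4 = 15 mM, k4 = 1.6 /s)

**The choice.** I decided to follow one thing through this flask: the fresh share, c(fresh carrier) over c(fresh carrier) plus c(spent carrier), since substrate reacts with the fresh form.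

**The ladder.** A spent carrier met the charged salt every 0.0287 s, far quicker than the 0.99 s half-life of fresh carrier in the second step, so I held the exchange at equilibrium. Next came substrate, whose time with every carrier fresh was 71.4 s, against a run of 2.5 min. Trapping came last, with a half-life of 8.9 min, longer than either the substrate's time or the run.

**The reserve.** Both salts sit in one phase, so the phase ratio cancels from the equilibrium. I therefore defined the exchange reserve, the equilibrium constant of the exchange times salt charged over substrate charged, 1.92. With a fraction x of substrate turned over, I took fresh over spent carrier as the reserve minus the constant times x, all over x, counting the salt used by turnover.

**Going round.** With every carrier fresh, the pseudo-first-order decay gave 87.8% as a first answer. Putting that back, I took the fresh share at mid-run, where a first-order decay leaves the square root of its final fraction. That put 0.650 of the substrate turned over at mid-run, giving a fresh share of 0.575 and then 70.1%. The next round gave 0.453, 0.725 and 78.2%. The third gave 0.533, 0.667 and 75.4%, which I kept as my estimate, with trapping left out of it.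

**The changes.** Sunday's doubles the reserve. Two rounds gave a share of 0.812, then 0.426 of substrate left at mid-run and 0.836, so 82.7%. Wednesday's and Tuesday's act on crystals, which count with product, and neither enters the first three steps.

**The result.** The forecast gave 74%, Sunday's and 82%, reasoning that “only doubling the salt helps”. The simulation gave 74.5%, and 82.3% after Sunday's, a gain of 7.8 percentage points, while Wednesday's gained 0 points and Tuesday's 0 points.

**The neighbour.** In this flask at 2.50 min, the reserve and 74.5% gave a share of 49.5%. This flask held fresh carrier at 45.4%, spent at 48.5% and trapped intermediate at 6.16%, so the fresh share of the first two read 48.3%. The neighbour flask has the same charges and the same reserve, read at 40 s. There, one round from 0.244 turned over at mid-run gave a share of 0.862 and 38.3%, and that flask stood at 37.9%.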